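**Two amounts.** Watch how the charges of free catalyst and impurity stand to each other in these flasks, since we shall read both new flasks from that difference.

| flask | starting material | second substrate | free catalyst | impurity | remark | time |
|---|---|---|---|---|---|---|
| elm | 0.050 M | 0.10 M | 1.7 mM | 0.70 mM | run made earlier |  |
| alder | 0.050 M | 0.10 M | 1.1 mM | 1.4 mM | run made earlier |  |
| Monday's | 0.050 M | 0.100 M | 1.1 mM | 0.70 mM |  | 2.0 min |
| Saturday's | 0.050 M | 0.200 M | 1.1 mM | 0.70 mM |  | 2.0 min |

- elm (time / s: catalyst intermediate A / %, target / %, starting material / %): 10.0: 0.6, 31.4, 68.8; 12.0: 0, 35.4, 64.3; 20.0: 0.4, 51.6, 46.8; 40.0: 0.1, 78.3, 21.6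
- alder (time / s: catalyst intermediate A / %, target / %, starting material / %): 10.0: 0, 4.3, 96.1; 15.0: 0, 4.5, 95.5; 25.0: 0, 5.2, 95.7; 30.0: 0.1, 4.8, 95.5; 40.0: 0, 4.0, 95.5

(each reading ± 0.3 percentage points)

- the analysis behind the earlier runs scatters by 0.3 percentage points, standard deviation

- which of these there is most of at the end, counted by the starting material in it, Monday's (starting material / catalyst intermediate A / target)
- which of these there is most of at the end, counted by the starting material in it, Saturday's (starting material / catalyst intermediate A / target)
- the largest of these amounts at the end, in percent of the starting material charged, Monday's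
- the largest of these amounts at the end, in percent of the starting material charged, Saturday's

Elm, with impurity below free catalyst, reaches 78.3% target at 40.0 s. Alder, with impurity above free catalyst, stays between 4.0% and 5.2% target from 10.0 s on. We read this as one impurity taking one catalyst. Our quantity is the free catalyst charged minus the impurity charged, the surviving catalyst 0.400 mM, for Monday's and Saturday's alike. It is 1.00 mM for elm and −0.300 mM, below zero, for alder.

**Our reckoning.** Elm's last reading gives a pseudo-first-order constant of 0.0383 s⁻¹. Assuming first order in surviving catalyst, we scale it by 0.400, which gives Monday's 84.1% target at 2.0 min. Neither earlier run changed [second substrate], so for Saturday's we have no reading of its effect.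

**The forecast.** It names target for Monday's, at 85% (80% to 89%), and target for Saturday's, at 85% (78% to 91%), reasoning that “Saturday's doubled second substrate should change little”. Our 84.1% for Monday's is lower than its figure, and for Saturday's we offer no figure of our own.

**The flasks.** Monday's gives target at 85.2%. Saturday's gives target at 75.8%, below the forecast's range.

    starting material + free catalyst ⇌ catalyst intermediate A (K = 12.0 M⁻¹, k = 110 M⁻¹ s⁻¹)
    catalyst intermediate A → free catalyst + target (k = 13.0 s⁻¹)
    second substrate + free catalyst ⇌ catalyst intermediate B (K = 6.40 M⁻¹, k = 130 M⁻¹ s⁻¹)
    catalyst intermediate B → free catalyst + second product (k = 1.40 s⁻¹)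
    free catalyst + impurity → spent catalyst (k = 2100 M⁻¹ s⁻¹)
    2 catalyst intermediate A ⇌ resting dimer (K = 1000 M⁻¹, k = 120 M⁻¹ s⁻¹)

**Where it stands.** At 2.00 min on Saturday's, spent catalyst stands at 63.6% of the catalyst charged, leaving the 36.4% that surviving catalyst gives, and of that catalyst intermediate B holds 17.6%, free catalyst 17.7%, catalyst intermediate A 1.06% and resting dimer 0.0304%, against 11.3%, 24.2%, 0.886% and 0.0234% on Monday's. On Monday's at 0.603 min, catalyst intermediate B falls back 15 times as fast as it goes on. A neighbour flask charged with 0.440 mM of free catalyst has −0.260 mM surviving catalyst, below zero, and stands at 3.00% target with 0% free catalyst and 37% of its impurity left, the 37.1% the difference gives.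

Readings and results were generated by integration from invented constants.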